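**Retrosynthetic overview**
- The target is the free hexaphenol of a tetra-O-benzyl ether; all benzyl groups are removed together at the end.
- The flavanone C2–C1' bond is cut to a biaryl boronic acid and 7-benzyloxy-5-methoxychromone; a rhodium-catalysed asymmetric 1,4-addition sets 2S.
- Key cut: the biaryl bond C3'(flavanone ring B)–C6(flavone ring A). Both carbons are natively nucleophilic (each ortho to a phenolic oxygen), so the ring B carbon is inverted to an aryl cation (phenol α-cation, enolonium-type) equivalent, an aryllead triacetate, which arylates the C6–H of apigenin 7,4'-dibenzyl ether ortho to its free 5-OH.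
- Ring order: the flavone rings are bought intact as apigenin; then the biaryl bond; the chromone ring is closed separately from an acetophenone; the flavanone stereocentre comes last.
- The biaryl axis carries only OH, OH and H ortho to it and is not a stereogenic element.

Assumption: apigenin, [2-(benzyloxy)-5-bromophenyl]boronic acid and 1-(2,4-dihydroxy-6-methoxyphenyl)ethan-1-one are bought as catalogue compounds.

**Route**

Step 1
Reactants: 1 apigenin
Product: 2 apigenin 7,4'-dibenzyl ether
Conditions: BnBr (2.1 equiv), K2CO3 (2.5 equiv), DMF, 25 → 40 °C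
Reagents that add atoms: benzyl bromide, BrCc1ccccc1
Why: Williamson ether synthesis; the 7-OH and 4'-OH are alkylated while the 5-OH, hydrogen-bonded to the C4 carbonyl, stays free as the later directing group.

Step 2
Reactants: 2 apigenin 7,4'-dibenzyl ether; 3 [2-(benzyloxy)-5-bromophenyl]boronic acid
Product: 5 6-aryl flavone bromide (7-benzyloxy-6-[2-benzyloxy-5-bromophenyl]-2-[4-benzyloxyphenyl]-5-hydroxy-4H-chromen-4-one), via aryllead triacetate 4 (not isolated)
Conditions: 3 (1.4 equiv), Pb(OAc)4 (1.3 equiv), Hg(OAc)2 (10 mol %), CHCl3, 40 °C → rt; then 2 (1.0 equiv), pyridine (4 equiv), CHCl3, 60 °C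
Reagents that add atoms: none
Why: Pinhey arylation: boron-to-lead exchange turns the natively nucleophilic ring B carbon into an aryl cation equivalent on tetravalent lead, the 5-OH of 2 binds lead as the phenoxide, and ligand coupling delivers the aryl group to C6, the only free ortho carbon and the most electron-rich ring A position, with loss of Pb(OAc)2; this ortho C–H arylation is known for electron-rich and hindered phenols but is untested on a chelated 5-hydroxyflavone.

Step 3
Reactants: 5 6-aryl flavone bromide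
Product: 6 biaryl boronic acid
Conditions: B2(OH)4 (2 equiv), PdCl(XPhos)(2'-amino-1,1'-biphenyl-2-yl) (second-generation XPhos precatalyst, 3 mol %), XPhos (3 mol %), KOAc (3 equiv), EtOH/THF (1:1), 70 °C; aqueous work-up
Reagents that add atoms: tetrahydroxydiboron, OB(O)B(O)O
Why: Miyaura-type borylation (oxidative addition of zerovalent palladium/XPhos into the electron-rich aryl bromide, acetate-assisted transmetalation from diboron) gives the free boronic acid directly, and the chelated phenol, the flavone and the benzyl ethers are inert.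

Step 4
Reactants: 7 1-(2,4-dihydroxy-6-methoxyphenyl)ethan-1-one
Product: 8 4-O-benzyl acetophenone
Conditions: BnBr (1.05 equiv), K2CO3 (1.2 equiv), acetone, reflux
Reagents that add atoms: benzyl bromide, BrCc1ccccc1
Why: Williamson ether synthesis, selective for the 4-OH because the 2-OH is chelated to the acetyl carbonyl.

Step 5
Reactants: 8 4-O-benzyl acetophenone
Product: 10 chromone (7-benzyloxy-5-methoxy-4H-chromen-4-one), via enaminone 9 (not isolated)
Conditions: Me2NCH(OMe)2 (3 equiv), toluene, 100 °C; evaporate; then conc. HCl, CH2Cl2, 40 °C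
Reagents that add atoms: N,N-dimethylformamide dimethyl acetal, COC(OC)N(C)C
Why: Enaminone chromone synthesis: the acetyl CH3 condenses with the formamide acetal, then the phenol oxygen adds 6-endo to the protonated enaminone and dimethylamine is lost; no stereocentre is formed.

Step 6
Reactants: 6 biaryl boronic acid; 10 chromone
Product: 11 tetra-O-benzyl ether of the target
Conditions: 10 (2 equiv), [RhOH(cod)]2 (2.5 mol %) premixed with (S)-MeO-F12-BIPHEP [(S)-2,2'-bis[bis(3,4,5-trifluorophenyl)phosphino]-6,6'-dimethoxy-1,1'-biphenyl] (5.5 mol %), CH2Cl2/H2O (10:1), 35–40 °C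
Reagents that add atoms: none
Why: Hayashi–Miyaura asymmetric 1,4-addition: the aryl group is transferred from boron to monovalent rhodium and inserted into the chromone C2=C3 bond, and the (S)-bisphosphine is expected to direct it to the Re face of C2 (the sense that gives (S)-3-arylcyclohexanones), setting 2S; the base-free medium avoids chalcone ring-opening, and the flavone in 6 is a β,β-disubstituted enone that does not react.

Step 7
Reactants: 11 tetra-O-benzyl ether of the target
Product: 12 target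
Conditions: H2 (1 atm), Pd/C (10 wt %), THF/MeOH (2:1), rt, stopped after uptake of 4 equiv H2
Reagents that add atoms: none
Why: Catalytic hydrogenolysis cleaves the four benzyl aryl ethers under neutral conditions, which leave the aryl methyl ether intact and do not epimerise C2 (no base, so no retro-oxa-Michael opening).

**Compound list**
1 | apigenin, 5,7-dihydroxy-2-(4-hydroxyphenyl)-4H-chromen-4-one | O=c1cc(-c2ccc(O)cc2)oc2cc(O)cc(O)c12 | starting material
2 | 7-(benzyloxy)-2-[4-(benzyloxy)phenyl]-5-hydroxy-4H-chromen-4-one | O=c1cc(-c2ccc(OCc3ccccc3)cc2)oc2cc(OCc3ccccc3)cc(O)c12 | intermediate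
3 | [2-(benzyloxy)-5-bromophenyl]boronic acid | OB(O)c1cc(Br)ccc1OCc1ccccc1 | starting material
4 | [2-(benzyloxy)-5-bromophenyl]lead triacetate | CC(=O)O[Pb](OC(C)=O)(OC(C)=O)c1cc(Br)ccc1OCc1ccccc1 | intermediate (not isolated)
5 | 7-(benzyloxy)-6-[2-(benzyloxy)-5-bromophenyl]-2-[4-(benzyloxy)phenyl]-5-hydroxy-4H-chromen-4-one | O=c1cc(-c2ccc(OCc3ccccc3)cc2)oc2cc(OCc3ccccc3)c(-c3cc(Br)ccc3OCc3ccccc3)c(O)c12 | intermediate
6 | {4-(benzyloxy)-3-[7-(benzyloxy)-2-(4-(benzyloxy)phenyl)-5-hydroxy-4-oxo-4H-chromen-6-yl]phenyl}boronic acid | O=c1cc(-c2ccc(OCc3ccccc3)cc2)oc2cc(OCc3ccccc3)c(-c3cc(B(O)O)ccc3OCc3ccccc3)c(O)c12 | intermediate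
7 | 1-(2,4-dihydroxy-6-methoxyphenyl)ethan-1-one | CC(=O)c1c(O)cc(O)cc1OC | starting material
8 | 1-[4-(benzyloxy)-2-hydroxy-6-methoxyphenyl]ethan-1-one | CC(=O)c1c(O)cc(OCc2ccccc2)cc1OC | intermediate
9 | (E)-1-[4-(benzyloxy)-2-hydroxy-6-methoxyphenyl]-3-(dimethylamino)prop-2-en-1-one | CN(C)/C=C/C(=O)c1c(O)cc(OCc2ccccc2)cc1OC | intermediate (not isolated)
10 | 7-(benzyloxy)-5-methoxy-4H-chromen-4-one | COc1cc(OCc2ccccc2)cc2occc(=O)c12 | intermediate
11 | 7-(benzyloxy)-6-{2-(benzyloxy)-5-[(2S)-7-(benzyloxy)-5-methoxy-4-oxo-3,4-dihydro-2H-chromen-2-yl]phenyl}-2-[4-(benzyloxy)phenyl]-5-hydroxy-4H-chromen-4-one | COc1cc(OCc6ccccc6)cc2c1C(=O)C[C@@H](c1ccc(OCc6ccccc6)c(-c3c(OCc6ccccc6)cc4oc(-c5ccc(OCc6ccccc6)cc5)cc(=O)c4c3O)c1)O2 | intermediate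
12 | 5,7-dihydroxy-6-{2-hydroxy-5-[(2S)-7-hydroxy-5-methoxy-4-oxo-3,4-dihydro-2H-chromen-2-yl]phenyl}-2-(4-hydroxyphenyl)-4H-chromen-4-one | COc1cc(O)cc2c1C(=O)C[C@@H](c1ccc(O)c(-c3c(O)cc4oc(-c5ccc(O)cc5)cc(=O)c4c3O)c1)O2 | target

**Totals**
Total steps: 7. Longest linear sequence: 5 steps (1 → 2 → 5 → 6 → 11 → 12; steps 1, 2, 3, 6, 7).

**Steps most likely to fail**

Step 2 (lead-mediated C6–H arylation). Risks: the chelated 5-OH may exchange onto lead slowly; ipso attack at C4a could compete; the new biaryl is tri-ortho-substituted. Fallback, setting out from 2 and coming back at 6: 2 is iodinated ortho to the free 5-OH with BnMe3N·ICl2 and CaCO3 in CH2Cl2/MeOH at rt to give 7-(benzyloxy)-2-[4-(benzyloxy)phenyl]-5-hydroxy-6-iodo-4H-chromen-4-one F1. Conventional Suzuki–Miyaura coupling of F1 with purchased [2-(benzyloxy)-5-chlorophenyl]boronic acid (OB(O)c1cc(Cl)ccc1OCc1ccccc1; Pd(PPh3)4, Na2CO3, DME/H2O, 80 °C) gives 7-(benzyloxy)-6-[2-(benzyloxy)-5-chlorophenyl]-2-[4-(benzyloxy)phenyl]-5-hydroxy-4H-chromen-4-one F2. The chloro partner is used because its C–Cl bond is inert to this catalyst, so the boronic acid cannot couple with itself. Borylation of F2 under the step 3 conditions, which were developed for aryl chlorides, rejoins the route at 6.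

Step 6 (asymmetric 1,4-addition). Risks: the valuable boronic acid is the limiting partner and can protodeboronate; the 5-hydroxy-4-keto unit of 6 can bind rhodium like an acetylacetonate; the chromone is electron-rich; the sense and level of induction must be confirmed on the first run. Fallback, setting out from 2 (with 8 from step 4) and coming back at 11: purchased [2-(benzyloxy)-5-formylphenyl]boronic acid (OB(O)c1cc(C=O)ccc1OCc1ccccc1) is converted with Pb(OAc)4 and catalytic Hg(OAc)2 into [2-(benzyloxy)-5-formylphenyl]lead triacetate F3, which arylates 2 as in step 2 to give 4-(benzyloxy)-3-{7-(benzyloxy)-2-[4-(benzyloxy)phenyl]-5-hydroxy-4-oxo-4H-chromen-6-yl}benzaldehyde F4. Claisen–Schmidt condensation of F4 with 8 (KOH, EtOH/THF, rt) gives the 2'-hydroxychalcone (E)-1-[4-(benzyloxy)-2-hydroxy-6-methoxyphenyl]-3-(4-(benzyloxy)-3-{7-(benzyloxy)-2-[4-(benzyloxy)phenyl]-5-hydroxy-4-oxo-4H-chromen-6-yl}phenyl)prop-2-en-1-one F5. NaOAc in refluxing EtOH closes it by oxa-Michael addition to the racemic flavanone, racemic 11 F6; the 6'-methoxy group favours the closed form. The 2S enantiomer 11 is then isolated by preparative chromatography on a chiral stationary phase (amylose tris(3,5-dimethylphenylcarbamate), supercritical CO2/MeOH).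

Step 7 (fourfold hydrogenolysis). Risks: low solubility; reduction of the flavone C2=C3 bond; hydrogenolytic opening of the flavanone benzylic C–O bond. Fallback, setting out from 11 and coming back at 12, with no new compound (F0): non-reductive debenzylation with BCl3 (8 equiv) and pentamethylbenzene (12 equiv) in CH2Cl2 at −78 °C, quenched cold with MeOH. The benzyl cations are trapped by the arene, and at this temperature the peri 5-methoxy group, which BCl3 cleaves only near 0 °C, should survive.

**Further compounds**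
F1 | step 2 | 7-(benzyloxy)-2-[4-(benzyloxy)phenyl]-5-hydroxy-6-iodo-4H-chromen-4-one | O=c1cc(-c2ccc(OCc3ccccc3)cc2)oc2cc(OCc3ccccc3)c(I)c(O)c12
F2 | step 2 | 7-(benzyloxy)-6-[2-(benzyloxy)-5-chlorophenyl]-2-[4-(benzyloxy)phenyl]-5-hydroxy-4H-chromen-4-one | O=c1cc(-c2ccc(OCc3ccccc3)cc2)oc2cc(OCc3ccccc3)c(-c3cc(Cl)ccc3OCc3ccccc3)c(O)c12
F3 | step 6 | [2-(benzyloxy)-5-formylphenyl]lead triacetate | CC(=O)O[Pb](OC(C)=O)(OC(C)=O)c1cc(C=O)ccc1OCc1ccccc1
F4 | step 6 | 4-(benzyloxy)-3-{7-(benzyloxy)-2-[4-(benzyloxy)phenyl]-5-hydroxy-4-oxo-4H-chromen-6-yl}benzaldehyde | O=Cc1ccc(OCc2ccccc2)c(-c2c(OCc3ccccc3)cc3oc(-c4ccc(OCc5ccccc5)cc4)cc(=O)c3c2O)c1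
F5 | step 6 | (E)-1-[4-(benzyloxy)-2-hydroxy-6-methoxyphenyl]-3-(4-(benzyloxy)-3-{7-(benzyloxy)-2-[4-(benzyloxy)phenyl]-5-hydroxy-4-oxo-4H-chromen-6-yl}phenyl)prop-2-en-1-one | COc1cc(OCc2ccccc2)cc(O)c1C(=O)/C=C/c1ccc(OCc2ccccc2)c(-c2c(OCc3ccccc3)cc3oc(-c4ccc(OCc5ccccc5)cc4)cc(=O)c3c2O)c1
F6 | step 6 | racemic 11, 7-(benzyloxy)-6-{2-(benzyloxy)-5-[7-(benzyloxy)-5-methoxy-4-oxo-3,4-dihydro-2H-chromen-2-yl]phenyl}-2-[4-(benzyloxy)phenyl]-5-hydroxy-4H-chromen-4-one | COc1cc(OCc6ccccc6)cc2c1C(=O)CC(c1ccc(OCc6ccccc6)c(-c3c(OCc6ccccc6)cc4oc(-c5ccc(OCc6ccccc6)cc5)cc(=O)c4c3O)c1)O2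
F0 | step 7 | none | none
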